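The synthesis cuts two bonds at once: C3–C4 of the tetrahydrofuran ring (O1, C2–C5) and the bond from the C7' methylene to the guaiacyl ring. The feature exploited is that C3 bears the C9 oxymethyl arm and C4 the cis C7' arm. A C3–C9 epoxide is a masked C3 radical, an allyl group on O1 is its 5-exo acceptor, and the resulting C7' radical is a partner for an aryl–nickel species. One titanium/nickel operation should therefore close the ring, form two C–C bonds and set C3 and C4 from C2 alone. The precursor is the enantioenriched allyl ether of an O-benzylsyringyl epoxy carbinol, coupled with O-benzyl-4-bromoguaiacol. Debenzylation and feruloylation follow.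

Key step: step 6

Remark: locants are O1, C2 (syringyl), C3 (C9 arm), C4 (C7' arm), C5. For the epoxy carbinol, erythro is the (αR,2S) isomer, which the tartrate-controlled epoxidation of the (S)-carbinol delivers, whereas (αR,2R) is threo.

Step 1
Reactants: 1 syringaldehyde
Product: 2 4-(benzyloxy)-3,5-dimethoxybenzaldehyde
Conditions: BnBr (1.2 equiv), K2CO3 (2 equiv), DMF, 60 °C
Reagents that add atoms: benzyl bromide, BrCc1ccccc1
Why: Williamson ether synthesis on an acidic phenol with a primary benzylic bromide should be clean, and the benzyl ether withstands every later basic, Lewis-acidic and reducing-metal step.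

Step 2
Reactants: 2 4-(benzyloxy)-3,5-dimethoxybenzaldehyde; 3 vinylmagnesium bromide
Product: 5 rac-1-[4-(benzyloxy)-3,5-dimethoxyphenyl]prop-2-en-1-ol, via bromomagnesium alkoxide 4 (not isolated)
Conditions: CH2=CHMgBr (1.2 equiv), THF, −78 to 0 °C; sat. aq NH4Cl
Reagents that add atoms: none
Why: Grignard 1,2-addition to a non-enolisable aromatic aldehyde should give the carbinol with C2 racemic (resolved in step 3), and the buffered quench avoids acid-induced allylic transposition.

Step 3
Reactants: 5 rac-1-[4-(benzyloxy)-3,5-dimethoxyphenyl]prop-2-en-1-ol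
Product: 6 (R)-[4-(benzyloxy)-3,5-dimethoxyphenyl][(2S)-oxiran-2-yl]methanol (erythro)
Conditions: Ti(OiPr)4 (15 mol%), D-(−)-diisopropyl tartrate (18 mol%), anhydrous TBHP (0.45 equiv), 4 Å molecular sieves, CH2Cl2, −20 °C; citric acid work-up, chromatography
Reagents that add atoms: tert-butyl hydroperoxide, CC(C)(C)OO
Why: In this Sharpless kinetic-resolution epoxidation the (S)-carbinol is the fast-reacting partner of the (S,S)-tartrate catalyst and is epoxidised on the face giving the erythro (αR,2S) product, so sub-stoichiometric TBHP should consume only that enantiomer and fix C2 of the target, while the (R)-carbinol stays behind and is separated.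

Step 4
Reactants: 6 erythro epoxy carbinol; 7 allyl bromide
Product: 9 (2S)-2-{(R)-(allyloxy)[4-(benzyloxy)-3,5-dimethoxyphenyl]methyl}oxirane, via sodium alkoxide 8 (not isolated)
Conditions: allyl bromide (2 equiv), n-Bu4NI (5 mol%), THF, 0 °C, NaH (1.2 equiv) added last in portions, then rt
Reagents that add atoms: none
Why: Williamson O-allylation in an aprotic medium, with 8 trapped by excess 7 as it forms, should outrun Payne rearrangement and touches neither stereocentre.

Step 5
Reactants: 10 4-bromo-2-methoxyphenol
Product: 11 1-(benzyloxy)-4-bromo-2-methoxybenzene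
Conditions: BnBr (1.1 equiv), K2CO3 (2 equiv), acetone, reflux
Reagents that add atoms: benzyl bromide, BrCc1ccccc1
Why: Williamson ether synthesis on an unhindered phenol, to which the aryl bromide is inert.

Step 6
Reactants: 9 erythro epoxy allyl ether; 11 1-(benzyloxy)-4-bromo-2-methoxybenzene
Product: 15 di-O-benzyl-5-methoxylariciresinol [(2S,3R,4R)-2-[4-(benzyloxy)-3,5-dimethoxyphenyl]-4-[4-(benzyloxy)-3-methoxybenzyl]tetrahydrofuran-3-yl]methanol, via C3 titanoxy radical 12 (not isolated), via cyclised C7' radical 13 (not isolated), via titanium alkoxide 14 (not isolated)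
Conditions: NiBr2(dme) (10 mol%), 4,4'-di-tert-butyl-2,2'-bipyridine (12 mol%), Cp2TiCl2 (20 mol%), Mn powder (3 equiv), Et3N·HCl (1.5 equiv), 11 (1.5 equiv), DMPU, 25 °C, argon, 9 added by syringe pump
Reagents that add atoms: none
Why: Proposed new method: Cp2TiCl, made in the flask from Cp2TiCl2 and Mn, should break the C3–O bond of the terminal epoxide homolytically to give the secondary radical 12 with C9 held as a titanium alkoxide; 12 adds to the allyl alkene to form C3–C4 and the primary radical 13, which is caught by the aryl–nickel bromide arising from 11 and zerovalent nickel, and reductive elimination from the trivalent nickel species forms C7'–aryl, after which Et3N·HCl protonates alkoxide 14 and returns Cp2TiCl2 while Mn re-reduces both metals. The closest known reaction types are titanocene-mediated epoxide-opening 5-exo cyclizations of epoxy allyl ethers, the nickel/titanocene reductive arylation of epoxides by aryl halides, and nickel-catalysed cyclization–arylation of alkenyl halides; joining them on one substrate is what is new. The tetrahydrofuran ring closes in the 5-exo-trig mode. C3 is planar in 12, so the epoxide configuration is erased and C3 is reset by the C2 stereocentre, whose aryl group sits pseudoequatorial in the chair-like (Beckwith–Houk) transition state and pushes the CH2OTi arm trans to itself; C4 is set in the same transition state, the alkene terminus lying cis to the C9 arm as is usual for 1-substituted hexenyl radicals and trans to the aryl group as is usual for 2-substituted ones. The step needs ring closure to outrun bimolecular interception of 12 (direct C3 arylation, or reduction by a second Cp2TiCl followed by deoxygenation), which the intrinsically fast closure of a β-allyloxyalkyl radical, the low metal loadings and the slow addition of 9 should secure. It also needs nickel rather than titanium or a hydrogen donor to take 13, hence catalytic titanium, an excess of 11 and DMPU in place of an ethereal solvent.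

Step 7
Reactants: 15 di-O-benzyl-5-methoxylariciresinol
Product: 16 5-methoxylariciresinol, 4-[(2S,3R,4R)-4-(4-hydroxy-3-methoxybenzyl)-3-(hydroxymethyl)tetrahydrofuran-2-yl]-2,6-dimethoxyphenol
Conditions: H2 (1 atm), 10% Pd/C, EtOAc–EtOH, rt, stopped at full debenzylation
Reagents that add atoms: none
Why: In catalytic hydrogenolysis under neutral conditions aryl benzyl ethers cleave much faster than the ring C2–O1 benzylic dialkyl ether, so the tetrahydrofuran and its three stereocentres should survive, and the step is placed before the reducible cinnamate alkene arrives.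

Step 8
Reactants: 16 5-methoxylariciresinol; 17 (E)-ferulic acid
Product: 19 target [(2S,3R,4R)-2-(4-hydroxy-3,5-dimethoxyphenyl)-4-(4-hydroxy-3-methoxybenzyl)tetrahydrofuran-3-yl]methyl (E)-3-(4-hydroxy-3-methoxyphenyl)prop-2-enoate, via C9 alkoxyphosphonium ferulate 18 (not isolated)
Conditions: 17 (1.2 equiv), PPh3 (1.3 equiv), DIAD (1.3 equiv, added last, dropwise), THF, 0 °C to rt
Reagents that add atoms: none
Why: In this Mitsunobu esterification only the aliphatic C9 alcohol can be activated as 18 and only the carboxylic acid, far more acidic than the three phenols, is ionised, so carboxylate displacement at the primary non-stereogenic C9 should give the ester without phenol protection and with the E alkene intact.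

Compound list
1 | syringaldehyde | COc1cc(C=O)cc(OC)c1O | starting material
2 | 4-(benzyloxy)-3,5-dimethoxybenzaldehyde | COc1cc(C=O)cc(OC)c1OCc1ccccc1 | intermediate
3 | vinylmagnesium bromide | C=C[Mg]Br | starting material
4 | bromomagnesium alkoxide of 5 (racemic) | C=CC(O[Mg]Br)c1cc(OC)c(OCc2ccccc2)c(OC)c1 | intermediate
5 | rac-1-[4-(benzyloxy)-3,5-dimethoxyphenyl]prop-2-en-1-ol | C=CC(O)c1cc(OC)c(OCc2ccccc2)c(OC)c1 | intermediate
6 | (R)-[4-(benzyloxy)-3,5-dimethoxyphenyl][(2S)-oxiran-2-yl]methanol, erythro | O[C@@H]([C@@H]1CO1)c1cc(OC)c(OCc2ccccc2)c(OC)c1 | intermediate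
7 | allyl bromide | C=CCBr | starting material
8 | sodium alkoxide of 6 | [Na+].[O-][C@@H]([C@@H]1CO1)c1cc(OC)c(OCc2ccccc2)c(OC)c1 | intermediate
9 | (2S)-2-{(R)-(allyloxy)[4-(benzyloxy)-3,5-dimethoxyphenyl]methyl}oxirane, erythro | C=CCO[C@@H]([C@@H]1CO1)c1cc(OC)c(OCc2ccccc2)c(OC)c1 | intermediate
10 | 4-bromo-2-methoxyphenol | COc1cc(Br)ccc1O | starting material
11 | 1-(benzyloxy)-4-bromo-2-methoxybenzene | COc1cc(Br)ccc1OCc1ccccc1 | intermediate
12 | C3 radical with C9 as Cp2Ti(Cl) alkoxide, C2 as in 9 (Cp written σ-bonded in the string) | C=CCO[C@@H]([CH]CO[Ti](Cl)(C1C=CC=C1)C1C=CC=C1)c1cc(OC)c(OCc2ccccc2)c(OC)c1 | intermediate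
13 | cyclised primary C7' radical, 2,3-trans-3,4-cis tetrahydrofuran, C9 as Cp2Ti(Cl) alkoxide | Cl[Ti](C1C=CC=C1)(C1C=CC=C1)OC[C@H]1[C@@H]([CH2])CO[C@@H]1c1cc(OC)c(OCc2ccccc2)c(OC)c1 | intermediate
14 | Cp2Ti(Cl) alkoxide of 15 | Cl[Ti](C1C=CC=C1)(C1C=CC=C1)OC[C@H]1[C@@H](Cc2ccc(OCc3ccccc3)c(OC)c2)CO[C@@H]1c1cc(OC)c(OCc2ccccc2)c(OC)c1 | intermediate
15 | di-O-benzyl-5-methoxylariciresinol, (2S,3R,4R), C2/C3 trans, C3/C4 cis | OC[C@H]1[C@@H](Cc2ccc(OCc3ccccc3)c(OC)c2)CO[C@@H]1c1cc(OC)c(OCc2ccccc2)c(OC)c1 | intermediate
16 | 5-methoxylariciresinol, (2S,3R,4R) | OC[C@H]1[C@@H](Cc2ccc(O)c(OC)c2)CO[C@@H]1c1cc(OC)c(O)c(OC)c1 | intermediate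
17 | (E)-ferulic acid | COc1cc(/C=C/C(O)=O)ccc1O | starting material
18 | C9-O-triphenylphosphonium salt of 16 with ferulate counter-ion | c1ccccc1[P+](c1ccccc1)(c1ccccc1)OC[C@H]1[C@@H](Cc2ccc(O)c(OC)c2)CO[C@@H]1c1cc(OC)c(O)c(OC)c1.COc1cc(/C=C/C([O-])=O)ccc1O | intermediate
19 | 9-O-(E)-feruloyl-5-methoxylariciresinol (CNP0289934.1) | COc1cc(/C=C/C(=O)OC[C@H]2[C@@H](Cc3ccc(O)c(OC)c3)CO[C@@H]2c2cc(OC)c(O)c(OC)c2)ccc1O | target

Total step count: 8. Longest linear sequence: 7 (steps 1, 2, 3, 4, 6, 7, 8).

Steps most likely to fail

Step 6 (proposed new method).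
- The radical events may fall out of step in four ways. The C3 radical may be captured before ring closure. The C7' radical may be reduced or abstract hydrogen before nickel reaches it. Halide may open the epoxide at C9. Nickel may insert into the allyl ether C–O bond.
- The fallback uses known chemistry, sets out from 9 and returns at 15. It splits the cascade into two established operations.
- Stoichiometric Cp2TiCl (Cp2TiCl2 2.5 equiv, Mn, THF, rt) performs the same epoxide opening and 5-exo closure. The excess titanium reagent intercepts the C7' radical. An iodine quench under neutral work-up should then give the primary iodide [(2S,3R,4R)-2-[4-(benzyloxy)-3,5-dimethoxyphenyl]-4-(iodomethyl)tetrahydrofuran-3-yl]methanol F1.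
- Nickel-catalysed reductive cross-electrophile coupling of F1 with 11 (NiI2, 4,4'-di-tert-butyl-2,2'-bipyridine, Mn, DMPU, 60 °C) tolerates free hydroxyl groups and should then deliver 15.

Step 3.
- Enantiomeric purity of the epoxide may erode once the slow enantiomer starts to react.
- The Lewis-acidic titanium may ionise the electron-rich benzylic carbinol, or isopropoxide may open the terminal epoxide.
- The fallback sets out from 5 and returns at 6. Resolution and epoxidation are separated.
- Lipase-catalysed transesterification (Candida antarctica lipase B, vinyl acetate, MTBE, rt) should follow the Kazlauskas rule. It should acetylate the (R)-carbinol to (R)-1-[4-(benzyloxy)-3,5-dimethoxyphenyl]prop-2-en-1-yl acetate F2 and leave (S)-1-[4-(benzyloxy)-3,5-dimethoxyphenyl]prop-2-en-1-ol F3.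
- After separation, hydroxyl-directed epoxidation of F3 (VO(acac)2 cat., TBHP, CH2Cl2, 0 °C) should give mainly 6.
- The minor threo epimer (R)-[4-(benzyloxy)-3,5-dimethoxyphenyl][(2R)-oxiran-2-yl]methanol F4 need not be removed. Its allyl ether (2R)-2-{(R)-(allyloxy)[4-(benzyloxy)-3,5-dimethoxyphenyl]methyl}oxirane F5, formed under the step 4 conditions, opens to the same radical 12.

Step 8.
- Phenol O-alkylation may compete, and displacement at the β-branched C9 may be sluggish.
- The fallback sets out from 15 and returns at 19. The cinnamate is built on the ester instead of being coupled as an acid.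
- Heating 15 with Meldrum's acid (toluene, 105 °C) should give the malonic half-ester 3-{[(2S,3R,4R)-2-[4-(benzyloxy)-3,5-dimethoxyphenyl]-4-[4-(benzyloxy)-3-methoxybenzyl]tetrahydrofuran-3-yl]methoxy}-3-oxopropanoic acid F6.
- Hydrogenolysis (H2, 10% Pd/C, EtOAc) should give the bis-phenol half-ester 3-{[(2S,3R,4R)-2-(4-hydroxy-3,5-dimethoxyphenyl)-4-(4-hydroxy-3-methoxybenzyl)tetrahydrofuran-3-yl]methoxy}-3-oxopropanoic acid F7.
- Knoevenagel–Doebner condensation of F7 with vanillin (pyridine, cat. piperidine, 55 °C) tolerates free phenols and is inherently E-selective. It should give 19.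

Further compounds
F1 | step 6 | [(2S,3R,4R)-2-[4-(benzyloxy)-3,5-dimethoxyphenyl]-4-(iodomethyl)tetrahydrofuran-3-yl]methanol | OC[C@H]1[C@@H](CI)CO[C@@H]1c1cc(OC)c(OCc2ccccc2)c(OC)c1
F2 | step 3 | (R)-1-[4-(benzyloxy)-3,5-dimethoxyphenyl]prop-2-en-1-yl acetate | CC(=O)O[C@H](C=C)c1cc(OC)c(OCc2ccccc2)c(OC)c1
F3 | step 3 | (S)-1-[4-(benzyloxy)-3,5-dimethoxyphenyl]prop-2-en-1-ol | O[C@@H](C=C)c1cc(OC)c(OCc2ccccc2)c(OC)c1
F4 | step 3 | (R)-[4-(benzyloxy)-3,5-dimethoxyphenyl][(2R)-oxiran-2-yl]methanol, threo | O[C@@H]([C@H]1CO1)c1cc(OC)c(OCc2ccccc2)c(OC)c1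
F5 | step 3 | (2R)-2-{(R)-(allyloxy)[4-(benzyloxy)-3,5-dimethoxyphenyl]methyl}oxirane, threo | C=CCO[C@@H]([C@H]1CO1)c1cc(OC)c(OCc2ccccc2)c(OC)c1
F6 | step 8 | malonic half-ester of 15 | OC(=O)CC(=O)OC[C@H]1[C@@H](Cc2ccc(OCc3ccccc3)c(OC)c2)CO[C@@H]1c1cc(OC)c(OCc2ccccc2)c(OC)c1
F7 | step 8 | malonic half-ester of 16 | OC(=O)CC(=O)OC[C@H]1[C@@H](Cc2ccc(O)c(OC)c2)CO[C@@H]1c1cc(OC)c(O)c(OC)c1
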